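**Strategy.** The route rests on disconnecting the bond between C5 of the lactone ring and the ipso carbon of the 4-hydroxy-3-methoxyphenyl ring. C5 is the one lactone carbon that is both benzylic and bound to the ring oxygen O1, so it can be handled as an acetal. In the precursor it carries the (−)-menthyloxy group of a butenolide auxiliary, whose C5 stereocentre first sets C4. Lewis-acid ionisation then lets guaiacol attack C5 through its carbon para to OH, anti to the C4 substituent. One operation forms the aryl–C5 bond, fixes the 4,5-trans relation and expels the auxiliary. C4 finally relays to C3 by hydrogenation of a benzylidene lactone.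

Key step: step 3

Assumption: (5R)-5-(l-menthyloxy)furan-2(5H)-one (the butenolide acetal of 5-hydroxyfuran-2(5H)-one with (−)-menthol) and O-TBS-vanillin are taken as catalogue compounds.

Ring numbering used throughout: O1, C2 (carbonyl), C3 (benzyl carbon), C4 (CH2O carbon), C5 (aryl carbon).

**Step 1**
Reactants: 1 (5R)-5-[(1R,2S,5R)-menthyloxy]furan-2(5H)-one
Product: 2 (4S,5R)-4-(hydroxymethyl)-5-[(1R,2S,5R)-menthyloxy]dihydrofuran-2(3H)-one
Conditions: hν (350 nm, Pyrex), Ph2CO (0.2 equiv), degassed MeOH, rt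
Reagents that add atoms: methanol, CO
Why: Benzophenone-sensitised photochemical radical hydroxymethylation; the nucleophilic hydroxymethyl radical adds to the β-carbon C4 of the butenolide on the face anti to the C5 menthyloxy group, which should set C4 as S (4,5-trans).

**Step 2**
Reactants: 2 (4S,5R)-4-(hydroxymethyl)-5-[(1R,2S,5R)-menthyloxy]dihydrofuran-2(3H)-one
Product: 3 (4S,5R)-4-[(tert-butyldiphenylsilyloxy)methyl]-5-[(1R,2S,5R)-menthyloxy]dihydrofuran-2(3H)-one
Conditions: TBDPSCl, imidazole, DMF, 0 °C → rt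
Reagents that add atoms: tert-butyl(chloro)diphenylsilane, CC(C)(C)[Si](Cl)(c1ccccc1)c1ccccc1
Why: Standard silylation of the primary alcohol; the acid-robust TBDPS ether should survive step 3 and keeps the CH2O group from taking up the carboxyl carbon once C5 is ionised.

**Step 3**
Reactants: 3 (4S,5R)-4-[(tert-butyldiphenylsilyloxy)methyl]-5-[(1R,2S,5R)-menthyloxy]dihydrofuran-2(3H)-one; 4 guaiacol (2-methoxyphenol, 2 equiv)
Product: 5 (4S,5R)-4-[(tert-butyldiphenylsilyloxy)methyl]-5-(4-hydroxy-3-methoxyphenyl)dihydrofuran-2(3H)-one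
Conditions: BF3·OEt2 (0.5 equiv), CH2Cl2, −40 → 0 °C
Reagents that add atoms: none
Why: BF3 ionises the acetal carbon C5 (by loss of menthol, or by opening of the C5–O1 bond to the menthyl-stabilised oxocarbenium carboxylate, which leads to the same product), and guaiacol attacks this cation through the carbon para to its hydroxyl group in a Friedel–Crafts alkylation; the closest known reaction types are phenol C-glycosylation of acetal donors and the arylation of pseudo-esters of aldehydo acids (3-alkoxyphthalides) to aryl lactones. No new ring results overall: the lactone either stays closed or, if it has opened, re-forms by 5-exo-trig capture of the benzylic cation by the carboxylate with loss of menthol. The new stereocentre C5 is controlled by C4: the arene (or the re-closing carboxylate) approaches anti to the CH2OTBDPS group, and because the electron-rich benzylic C5–O1 bond can re-ionise under the conditions, the more stable 4,5-trans lactone (5R) should also be the thermodynamic product. The step needs regioselectivity on the arene and 4,5-trans diastereoselectivity; the first rests on the stronger para-directing power of the free OH (hydrogen-bonded to the neighbouring OMe) over OMe, the second on the bulky C4 substituent. Only a small excess of guaiacol at low temperature is used so that the product is not ionised and arylated a second time, and the second arene of the target is not yet present, so it cannot cyclise onto C5.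

**Step 4**
Reactants: 5 (4S,5R)-4-[(tert-butyldiphenylsilyloxy)methyl]-5-(4-hydroxy-3-methoxyphenyl)dihydrofuran-2(3H)-one
Product: 6 (4S,5R)-4-[(tert-butyldiphenylsilyloxy)methyl]-5-[4-(tert-butyldimethylsilyloxy)-3-methoxyphenyl]dihydrofuran-2(3H)-one
Conditions: TBSCl, imidazole, DMF, rt
Reagents that add atoms: tert-butyl(chloro)dimethylsilane, CC(C)(C)[Si](C)(C)Cl
Why: Silylation of the phenol, needed before enolate chemistry; imidazole is too weak a base to open the p-hydroxybenzylic lactone through a quinone methide.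

**Step 5**
Reactants: 6 (4S,5R)-4-[(tert-butyldiphenylsilyloxy)methyl]-5-[4-(tert-butyldimethylsilyloxy)-3-methoxyphenyl]dihydrofuran-2(3H)-one; 7 4-(tert-butyldimethylsilyloxy)-3-methoxybenzaldehyde
Product: 11 (4S,5R,E)-3-[4-(tert-butyldimethylsilyloxy)-3-methoxybenzylidene]-4-[(tert-butyldiphenylsilyloxy)methyl]-5-[4-(tert-butyldimethylsilyloxy)-3-methoxyphenyl]dihydrofuran-2(3H)-one, via lithium enolate 8 (not isolated), via lithium aldolate 9 (not isolated), via mesylate 10 (not isolated)
Conditions: LiN(i-Pr)2 (LDA), THF, −78 °C; then 7; then MsCl, −78 → 0 °C; then DBU, 0 °C → rt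
Reagents that add atoms: none
Why: Aldol condensation; the lactone enolate adds to aldehyde 7, the aldolate is mesylated in the flask and DBU effects E1cB elimination to the conjugated (E)-benzylidene lactone, leaving C4 and C5 untouched and erasing the transient aldol stereocentres.

**Step 6**
Reactants: 11 (4S,5R,E)-3-[4-(tert-butyldimethylsilyloxy)-3-methoxybenzylidene]-4-[(tert-butyldiphenylsilyloxy)methyl]-5-[4-(tert-butyldimethylsilyloxy)-3-methoxyphenyl]dihydrofuran-2(3H)-one
Product: 12 (3S,4S,5R)-3-[4-(tert-butyldimethylsilyloxy)-3-methoxybenzyl]-4-[(tert-butyldiphenylsilyloxy)methyl]-5-[4-(tert-butyldimethylsilyloxy)-3-methoxyphenyl]dihydrofuran-2(3H)-one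
Conditions: H2 (1 atm), 10% Pd/C, Ph2S (0.01 equiv), EtOAc, rt
Reagents that add atoms: none
Why: Heterogeneous hydrogenation should deliver hydrogen to the exocyclic alkene from the face anti to the adjacent C4 CH2OTBDPS group (pushed pseudo-axial by allylic strain with the benzylidene aryl), setting C3 as S with the benzyl group cis to C4; sulfide-poisoned Pd/C reduces alkenes without hydrogenolysis of benzylic C–O bonds such as C5–O1.

**Step 7**
Reactants: 12 (3S,4S,5R)-3-[4-(tert-butyldimethylsilyloxy)-3-methoxybenzyl]-4-[(tert-butyldiphenylsilyloxy)methyl]-5-[4-(tert-butyldimethylsilyloxy)-3-methoxyphenyl]dihydrofuran-2(3H)-one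
Product: 13 (3S,4S,5R)-3-(4-hydroxy-3-methoxybenzyl)-5-(4-hydroxy-3-methoxyphenyl)-4-(hydroxymethyl)dihydrofuran-2(3H)-one
Conditions: TBAF, AcOH (1:1), THF, 0 °C → rt
Reagents that add atoms: none
Why: Fluoride cleaves the two aryl TBS ethers and the primary TBDPS ether in one operation; buffering with acetic acid should prevent epimerisation of the cis C3 centre and quinone-methide opening of the p-hydroxybenzylic lactone.

**Compound list**

1 | (5R)-5-[(1R,2S,5R)-menthyloxy]furan-2(5H)-one | O=C1C=C[C@H](O[C@@H]2C[C@H](C)CC[C@H]2C(C)C)O1 | starting material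
2 | (4S,5R)-4-(hydroxymethyl)-5-[(1R,2S,5R)-menthyloxy]dihydrofuran-2(3H)-one | O=C1C[C@@H](CO)[C@H](O[C@@H]2C[C@H](C)CC[C@H]2C(C)C)O1 | intermediate
3 | (4S,5R)-4-[(tert-butyldiphenylsilyloxy)methyl]-5-[(1R,2S,5R)-menthyloxy]dihydrofuran-2(3H)-one | O=C1C[C@@H](CO[Si](c2ccccc2)(c3ccccc3)C(C)(C)C)[C@H](O[C@@H]4C[C@H](C)CC[C@H]4C(C)C)O1 | intermediate
4 | guaiacol (2-methoxyphenol) | COc1ccccc1O | starting material
5 | (4S,5R)-4-[(tert-butyldiphenylsilyloxy)methyl]-5-(4-hydroxy-3-methoxyphenyl)dihydrofuran-2(3H)-one | O=C1C[C@@H](CO[Si](c2ccccc2)(c3ccccc3)C(C)(C)C)[C@H](c4ccc(O)c(OC)c4)O1 | intermediate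
6 | (4S,5R)-4-[(tert-butyldiphenylsilyloxy)methyl]-5-[4-(tert-butyldimethylsilyloxy)-3-methoxyphenyl]dihydrofuran-2(3H)-one | O=C1C[C@@H](CO[Si](c2ccccc2)(c3ccccc3)C(C)(C)C)[C@H](c4ccc(O[Si](C)(C)C(C)(C)C)c(OC)c4)O1 | intermediate
7 | 4-(tert-butyldimethylsilyloxy)-3-methoxybenzaldehyde | COc1cc(C=O)ccc1O[Si](C)(C)C(C)(C)C | starting material
8 | lithium enolate of 6 | [Li+].[O-]C1=C[C@@H](CO[Si](c2ccccc2)(c3ccccc3)C(C)(C)C)[C@H](c4ccc(O[Si](C)(C)C(C)(C)C)c(OC)c4)O1 | intermediate
9 | lithium aldolate (C3 and carbinol carbon as formed, diastereomer mixture) | O=C1C(C([O-])c5ccc(O[Si](C)(C)C(C)(C)C)c(OC)c5)[C@@H](CO[Si](c2ccccc2)(c3ccccc3)C(C)(C)C)[C@H](c4ccc(O[Si](C)(C)C(C)(C)C)c(OC)c4)O1.[Li+] | intermediate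
10 | mesylate of the aldol (diastereomer mixture) | O=C1C(C(OS(C)(=O)=O)c5ccc(O[Si](C)(C)C(C)(C)C)c(OC)c5)[C@@H](CO[Si](c2ccccc2)(c3ccccc3)C(C)(C)C)[C@H](c4ccc(O[Si](C)(C)C(C)(C)C)c(OC)c4)O1 | intermediate
11 | (4S,5R,E)-3-[4-(tert-butyldimethylsilyloxy)-3-methoxybenzylidene]-4-[(tert-butyldiphenylsilyloxy)methyl]-5-[4-(tert-butyldimethylsilyloxy)-3-methoxyphenyl]dihydrofuran-2(3H)-one | COc5cc(/C=C1\[C@@H](CO[Si](c2ccccc2)(c3ccccc3)C(C)(C)C)[C@H](c4ccc(O[Si](C)(C)C(C)(C)C)c(OC)c4)OC1=O)ccc5O[Si](C)(C)C(C)(C)C | intermediate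
12 | (3S,4S,5R)-3-[4-(tert-butyldimethylsilyloxy)-3-methoxybenzyl]-4-[(tert-butyldiphenylsilyloxy)methyl]-5-[4-(tert-butyldimethylsilyloxy)-3-methoxyphenyl]dihydrofuran-2(3H)-one | O=C1[C@@H](Cc5ccc(O[Si](C)(C)C(C)(C)C)c(OC)c5)[C@@H](CO[Si](c2ccccc2)(c3ccccc3)C(C)(C)C)[C@H](c4ccc(O[Si](C)(C)C(C)(C)C)c(OC)c4)O1 | intermediate
13 | (3S,4S,5R)-3-(4-hydroxy-3-methoxybenzyl)-5-(4-hydroxy-3-methoxyphenyl)-4-(hydroxymethyl)dihydrofuran-2(3H)-one | COc1cc(C[C@@H]2C(=O)O[C@@H](c3ccc(O)c(OC)c3)[C@@H]2CO)ccc1O | target

**Totals.** Total step count: 7. Longest linear sequence: 7 steps (1 → 13).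

**Steps most likely to fail**

1. Step 3 (key step). What may go wrong:
   - regiochemical leakage of the arene attack to the carbon para to OMe or ortho to OH;
   - a second ionisation of the benzylic C5–O1 bond followed by a second arylation;
   - incomplete facial control at C5.

   Fallback (radical cross-coupling with a regiodefined aryl metal): it sets out from 3 and comes back at 6, so step 4 is not needed. Aqueous trifluoroacetic acid in THF should hydrolyse the menthyl acetal to the pseudo-acid (4S)-4-[(tert-butyldiphenylsilyloxy)methyl]-5-hydroxydihydrofuran-2(3H)-one F1. Thionyl chloride with a trace of DMF should convert it into the pseudo-chloride (4S)-4-[(tert-butyldiphenylsilyloxy)methyl]-5-chlorodihydrofuran-2(3H)-one F2. Separately, commercial 4-bromo-2-methoxyphenol is silylated (TBSCl, imidazole) to (4-bromo-2-methoxyphenoxy)(tert-butyl)dimethylsilane F3, and bromine–lithium exchange (n-BuLi, THF, −78 °C) followed by ZnBr2 gives [4-(tert-butyldimethylsilyloxy)-3-methoxyphenyl]zinc bromide F4. Negishi coupling of F2 with F4 under NiCl2·glyme and 4,4′,4″-tri-tert-butyl-2,2′:6′,2″-terpyridine in DMF, as practised for glycosyl halides, should give 6. The C5 radical should be captured anti to the C4 substituent, and the position of the new bond on the arene is fixed by the carbon–zinc bond.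

2. Step 6. What may go wrong:
   - poor facial selectivity of hydrogen delivery, because the C5 aryl group sits on the face opposite to the C4 group;
   - hydrogenolysis of the benzylic C5–O1 bond.

   Fallback (conjugate hydride addition and kinetic protonation instead of surface hydrogenation): it sets out from 11 and comes back at 12. LiBH(s-Bu)3 in THF at −78 °C should add hydride to the benzylidene carbon and give the lithium enolate of the 3-benzyl lactone F5. Protonation of F5 at −78 °C with the bulky donor 2,6-di-tert-butyl-4-methylphenol should occur anti to the C4 substituent and give the 3,4-cis lactone 12, with no hydrogenolysis pathway available.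

3. Step 5. What may go wrong:
   - retro-aldol loss or incomplete elimination in the one-flask sequence;
   - base-mediated migration of the exocyclic double bond into the ring, which would erase C4.

   Fallback (olefination instead of aldol and elimination): it sets out from 6 and comes back at 11. LiN(i-Pr)2 (2.2 equiv) and diethyl chlorophosphate should give, through the enol phosphate and its 1,3-phosphorus shift, the α-phosphono lactone (4S,5R)-3-(diethoxyphosphoryl)-4-[(tert-butyldiphenylsilyloxy)methyl]-5-[4-(tert-butyldimethylsilyloxy)-3-methoxyphenyl]dihydrofuran-2(3H)-one F6. Horner–Wadsworth–Emmons reaction of F6 with aldehyde 7 (NaH, THF, 0 °C) should give 11 directly.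

**Further compounds**

F1 | step 3 | (4S)-4-[(tert-butyldiphenylsilyloxy)methyl]-5-hydroxydihydrofuran-2(3H)-one (C5 epimers) | O=C1C[C@@H](CO[Si](c2ccccc2)(c3ccccc3)C(C)(C)C)C(O)O1
F2 | step 3 | (4S)-4-[(tert-butyldiphenylsilyloxy)methyl]-5-chlorodihydrofuran-2(3H)-one (C5 epimers) | O=C1C[C@@H](CO[Si](c2ccccc2)(c3ccccc3)C(C)(C)C)C(Cl)O1
F3 | step 3 | (4-bromo-2-methoxyphenoxy)(tert-butyl)dimethylsilane | COc1cc(Br)ccc1O[Si](C)(C)C(C)(C)C
F4 | step 3 | [4-(tert-butyldimethylsilyloxy)-3-methoxyphenyl]zinc bromide | COc1cc([Zn]Br)ccc1O[Si](C)(C)C(C)(C)C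
F5 | step 6 | lithium enolate of the 3-benzyl lactone | [Li+].[O-]C1=C(Cc2ccc(O[Si](C)(C)C(C)(C)C)c(OC)c2)[C@@H](CO[Si](c3ccccc3)(c4ccccc4)C(C)(C)C)[C@H](c5ccc(O[Si](C)(C)C(C)(C)C)c(OC)c5)O1
F6 | step 5 | (4S,5R)-3-(diethoxyphosphoryl)-4-[(tert-butyldiphenylsilyloxy)methyl]-5-[4-(tert-butyldimethylsilyloxy)-3-methoxyphenyl]dihydrofuran-2(3H)-one | O=C1C(P(=O)(OCC)OCC)[C@@H](CO[Si](c2ccccc2)(c3ccccc3)C(C)(C)C)[C@H](c4ccc(O[Si](C)(C)C(C)(C)C)c(OC)c4)O1
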